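The time of reading of north is what I must settle before I charge it: I can leave it at 1.5 h, or take it as a run for double product and stop it sooner.

| flask | starting material | partner | remark | time |
|---|---|---|---|---|
| midnight | 20 mM | 15 mM | run made earlier |  |
| noon | 20 mM | 70 mM | run made earlier |  |
| north | 20 mM | 50.0 mM |  | 1.5 h |
| south-west | 20 mM | 80.0 mM |  | 1.5 h |
| south | 20 mM | 20.0 mM |  | 1.5 h |

| run | time / min | double product / % | triple product / % |
|---|---|---|---|
| midnight | 10.0 | 0.9 | 0 |
| midnight | 20.0 | 1.2 | 0.1 |
| midnight | 25.0 | 0.7 | 0.7 |
| midnight | 40.0 | 2.2 | 1.0 |
| midnight | 50.0 | 2.0 | 0.9 |
| noon | 10.0 | 5.2 | 3.2 |
| noon | 20.0 | 8.0 | 11.1 |
| noon | 25.0 | 7.5 | 14.5 |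
| noon | 40.0 | 6.3 | 21.6 |
| noon | 50.0 | 4.6 | 24.5 |

(readings scatter by 0.3 percentage points)



* which of these holds the largest part of the starting material at the end of north (triple product / starting material / double product / single product)
* which of these holds the largest part of the starting material at the end of south-west (triple product / starting material / double product / single product)
* which of these holds the largest part of the starting material at the end of south (triple product / starting material / double product / single product)
* double product at the end of north, in percent of the starting material charged

Between 10.0 min and 25.0 min of the noon run, triple product rises by 11 percentage points while double product reads about 8.0%. If that step runs in proportion to double product and partner, scaling from 70 mM to 50.0 mM of charged partner gives the consumption half-life of double product, its half-life against partner in north, as 10.3 min, a value that carries the scatter of the readings. Because this is shorter than 1.5 h, I expect the reading at the end of north to show double product made in the last part of the run rather than a store built up early. Noon's double product curve is the nearest guide I have, but north holds less partner than noon, so I take that curve for its direction, not as north's own. From 8.0% to 4.6% the noon readings fall at 1.11 h⁻¹, which continued to 1.5 h gives a rough 2.20% for noon. So I leave north at 1.5 h, as a run that is not for double product.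

The forecast names single product, single product and single product as largest in north, south-west and south, because the reaction “leaves most material stranded as single product”, and it puts double product at the end of north at 5%, higher than the 2.20% I continued for noon.

The flask gives triple product as largest in north, triple product in south-west and starting material in south, with 2.72% of double product at the end of north.

    starting material + partner → single product (k = 0.0206 M⁻¹ s⁻¹)
    triple product ⇌ isomer of the product (K = 1.08, k = 2.52 × 10⁻⁴ s⁻¹)
    partner + double product → triple product (k = 0.0393 M⁻¹ s⁻¹)
    single product → decomposed reagent (k = 5.73 × 10⁻⁴ s⁻¹)
    partner + single product → double product (k = 0.00959 M⁻¹ s⁻¹)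

In north at 0.199 h, double product has a half-life of 0.13 h by its step to triple product, shorter than 1.5 h, which spans 8.74 of my half-lives. In north it is then made 1.91 times as fast as it is used, but at 1.50 h that ratio is 0.531. For north read at 25 min, 2.43 of my half-lives have passed, so I expect part of the double product made early to be still there; the computed value is 6.72%, above the 2.72% at 1.5 h.

The earlier runs and the new flask were computed with made-up constants; the scatter is artificial.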